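**Early times.** In the first seconds, a substrate molecule that reacts either couples or falls apart to side product. Both routes are first order in substrate, so substrate cancels from the ratio of their forward rates, and one number may carry the flask.

common to all: substrate 0.10 M; gas 26 mM (held); time 10 s
- alder: temperature −20 °C
- ash: temperature 5 °C

    substrate + coupling partner ⇌ target (K1 = 13 M⁻¹, k1 = 2.2 M⁻¹ s⁻¹, Ea1 = 56.0 kJ mol⁻¹, ΔH1 = −38.0 kJ mol⁻¹)
    gas ⇌ coupling partner, rate k2*(csat - [coupling partner]) (k2 = 0.58 s⁻¹, csat = 26 mM)
    crystals ⇌ target, rate k3*(cs3 - [target]) while solid is left; crystals form when [target] > cs3 (cs3 = 1.4 mM, k3 = 0.55 s⁻¹)
    substrate → side product (k4 = 0.013 s⁻¹, Ea4 = 81.0 kJ mol⁻¹)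
    (constants at 5 °C)

- for target the crystals are counted in
- as a solid, counted per litre of solution: crystals
- at the start none of coupling partner is dissolved
- the constants hold at 5 °C; other temperatures follow from the activation energies and enthalpies

1. the flask with the highest share of target in all that became target or side product ("all alike" if they lie within 1.5 percentage points) (alder / ash / all alike)
2. share of target in all that became target or side product, alder
3. share of target in all that became target or side product, ash

**First round.** Set [coupling partner] at 26 mM and ignore the way back. Coupling over loss, a selectivity factor, is then 4.40 in ash. Cooling to alder slows coupling 11-fold and the loss 32-fold, which gives 12.8 in alder.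

**Second round.** Now put that rate back in. Steady coupling must be fed from the gas, so [coupling partner] sags below saturation by the rate over 0.58 s⁻¹. Once target leaves as crystals as fast as it is made, dissolved [target] stands above 1.4 mM by the rate over 0.55 s⁻¹, and it runs back at 0.169 s⁻¹ in ash. I drop the back-flow at [target] = 1.4 mM, which is 0.237 mM s⁻¹ and much smaller than the forward 5.72 mM s⁻¹ in ash.

Both corrections scale with the rate, so going round until nothing changes divides the first number by one plus two terms. In ash these are 0.379 for the gas and 0.308 for the way back. In alder they are 0.0347 and 0.00556. That leaves 2.61 in ash and 12.3 in alder. Call this the net coupling number, target made per side product.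

**Reading it.** The share is the number over one plus itself: 92.5 % for alder and 72.3 % for ash, so the higher share is in alder.

**Is one enough?** Not quite. No coupling partner is dissolved at the start, and its approach to 26 mM has a time constant of 1.72 s, which is shorter than 10 s but not negligible. The loss runs meanwhile, so I expect both shares to come out slightly high.

**The result.** The forecast names alder, at 91 % and 69.5 %, and holds that “crystallisation helps by keeping dissolved target low”. The flasks give alder, with 91.1 % in alder and 69.1 % in ash, both below my reckoning.

**Early against late.** In ash, dissolved target is made 1.81 times as fast as it is used up at 2.71 s, and that ratio has come to 0.937 at 10.0 s. Target per side product gathered in ash up to then reads 2.24, against a net coupling number of 2.61, and the same ash flask read at 40 s, with a share of 70.8 %, reads 2.43.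

The constants used here stand for no real mixture; what happens was integrated by code.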